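Locants: ten-membered ring C1 (ketone), C2=C3 (C3 on the ring oxygen), C4 (bears C15)=C5, C6 (lactone O), C7, C8 (methacrylate O), C9, C10 (ring oxygen, methyl C14); lactone C11(=C13)–C12. The enabling feature is the dienol ether C2=C3–C4=C5, ring-trans at C2=C3 (that bond lies in the furanone ring O–C3–C2–C1–C10) and ring-cis at C4=C5: the pattern left by conrotatory opening of a cis-fused cyclobutene C2–C3=C4–C5 when C2–C5 breaks.
Retrosynthesis: remove the two esters and C13; reconnect C2–C5 (ten-membered ring back to an eight-membered ring plus cyclobutene); cut C2–C3 and C4–C5 ([2+2]) to a cis-cyclooctenone with an ynol ether on O10; then cut C2=C5 (metathesis), C1–C2 and C5–C6 (vinyl additions), C7–C8 (aldol) and C9–C10 (enolate alkylation).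
Forward: lactic acid gives quaternary C10 carrying the ynol ether masked as a 1,2-dichlorovinyl ether; an aldol joins C7–C8; the lactone ring is closed, then the eight-membered ring; the ynol ether is unmasked; irradiation closes the five-membered O–C3–C2–C1–C10 ring and the cyclobutene; heating opens the cyclobutene to the ten-membered ring; methylenation and two acylations finish.
Stereochemistry: C10 from (S)-lactic acid (alkylation with retention through the tert-butyl dioxolanone); C7 and C8 from an oxazolidinone syn-aldol; C6 from a reagent-controlled ketone reduction; transient C2 and C5 from C10 through the tether; both ring-olefin geometries from the furanone ring and conrotation.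

Key step: step 18

Remark: an alkynyl ether needs organolithium base for its formation, so it is carried as the dichlorovinyl ether through ring closure, and both carbonyl groups are held at the alcohol level for the unmasking step only.
Remark: 22–25 are mixtures at C1 and C12 (both become carbonyl carbons in 26); the C7 descriptor is S in the 8-O-silyl compounds from 19 onward and R in the 8-hydroxy and 8-acyloxy compounds by priority rules alone, the spatial arrangement being unchanged.

Step 1
Reactants: 1 (S)-lactic acid
Product: 2 (2S,5S)-2-tert-butyl-5-methyl-1,3-dioxolan-4-one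
Conditions: t-BuCHO, TsOH·H2O (cat.), H2SO4 (cat.), pentane, reflux (water separator); cis isomer crystallised
Reagents that add atoms: pivalaldehyde, CC(C)(C)C=O
Why: Acid-catalysed acetalisation (first stage of self-regeneration of stereocentres) should favour the cis acetal under thermodynamic control, the lactic acid centre setting the acetal carbon, and crystallisation should remove the trans isomer.

Step 2
Reactants: 2 (2S,5S)-2-tert-butyl-5-methyl-1,3-dioxolan-4-one
Product: 4 (2S,5R)-2-tert-butyl-5-methyl-5-(prop-2-enyl)-1,3-dioxolan-4-one, via lithium enolate 3 (not isolated)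
Conditions: LiN(i-Pr)2, THF, −78 °C; CH2=CHCH2Br, −78 → −20 °C
Reagents that add atoms: allyl bromide, C=CCBr
Why: Enolate alkylation of the dioxolanone should occur on the face opposite the tert-butyl group, so the allyl group (C9, C8) takes the place of the original hydrogen with retention and fixes C10 as R.

Step 3
Reactants: 4 (2S,5R)-2-tert-butyl-5-methyl-5-(prop-2-enyl)-1,3-dioxolan-4-one
Product: 5 (R)-2-hydroxy-2-methyl-1-(morpholin-4-yl)pent-4-en-1-one
Conditions: morpholine, i-PrMgCl, THF, −20 → 20 °C
Reagents that add atoms: morpholine, C1COCCN1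
Why: Aminolysis of the acylal-type ester by the magnesium amide (ester-to-amide exchange) should open the hindered dioxolanone, expel pivalaldehyde and free the tertiary alcohol, giving a C1 amide with no acidic α-hydrogen that later serves as a ketone precursor.

Step 4
Reactants: 5 (R)-2-hydroxy-2-methyl-1-(morpholin-4-yl)pent-4-en-1-one
Product: 7 (R)-2-[(E)-1,2-dichloroethenyloxy]-2-methyl-1-(morpholin-4-yl)pent-4-en-1-one, via potassium alkoxide 6 (not isolated)
Conditions: KH, THF, 0 → 20 °C; Cl2C=CHCl, −50 → 20 °C
Reagents that add atoms: trichloroethylene, ClC=C(Cl)Cl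
Why: In the first stage of the trichloroethylene route to alkynyl ethers, base should turn trichloroethylene into dichloroacetylene, to which the tertiary alkoxide adds anti to give the (E)-1,2-dichlorovinyl ether, a masked ynol ether (C3, C4) that tolerates base, acid and ruthenium carbenes.

Step 5
Reactants: 7 (R)-2-[(E)-1,2-dichloroethenyloxy]-2-methyl-1-(morpholin-4-yl)pent-4-en-1-one
Product: 9 (R)-3-[(E)-1,2-dichloroethenyloxy]-3-methyl-4-(morpholin-4-yl)-4-oxobutanal (the C8 aldehyde), via secondary ozonide 8 (not isolated)
Conditions: O3, CH2Cl2, −78 °C (Sudan red 7B end point); PPh3, −78 → 20 °C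
Reagents that add atoms: ozone, O=[O+][O-]
Why: Ozonolysis with reductive work-up should cleave the electron-rich terminal alkene well before the electron-poor dichlorovinyl ether and leave the C8 aldehyde.

Step 6
Reactants: 10 (R)-4-benzyl-1,3-oxazolidin-2-one; 11 4-tert-butoxy-4-oxobutanoic acid
Product: 13 tert-butyl 4-[(4R)-4-benzyl-2-oxo-1,3-oxazolidin-3-yl]-4-oxobutanoate, via mixed pivalic anhydride 12 (not isolated)
Conditions: t-BuCOCl, Et3N, THF, −20 °C; then 10, LiCl, −20 → 20 °C
Reagents that add atoms: none
Why: N-Acylation of the oxazolidinone through the mixed pivalic anhydride with LiCl and Et3N is the standard mild preparation of Evans imides and should leave the tert-butyl ester untouched.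

Step 7
Reactants: 13 tert-butyl 4-[(4R)-4-benzyl-2-oxo-1,3-oxazolidin-3-yl]-4-oxobutanoate; 9 (R)-3-[(E)-1,2-dichloroethenyloxy]-3-methyl-4-(morpholin-4-yl)-4-oxobutanal
Product: 15 syn-aldol adduct (7R,8S,10R): imide carbonyl at C6, CH2CO2t-Bu (C11, C12) on C7, free 8-OH, 10-methyl, 10-O-(E)-1,2-dichlorovinyl, C1 morpholine amide, via (Z)-boron enolate 14 (not isolated)
Conditions: n-Bu2BOTf, i-Pr2NEt, CH2Cl2, −78 → 0 °C; 9, −78 → 0 °C; aq. NaH2PO4/Na2HPO4 (pH 7), MeOH, H2O2, 0 °C
Reagents that add atoms: none
Why: In the Evans syn-aldol reaction the (Z)-boron enolate should react through a closed chair transition state on the face away from the benzyl group, setting C7 (R) and C8 (S) together, while the tert-butyl ester keeps the new hydroxyl from lactonising.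

Step 8
Reactants: 15 syn-aldol adduct (7R,8S,10R)
Product: 16 C6 Weinreb amide (7R,8S,10R): N-methoxy-N-methyl amide at C6, otherwise as 15
Conditions: MeNH(OMe)·HCl, AlMe3, CH2Cl2, −20 → 0 °C
Reagents that add atoms: N,O-dimethylhydroxylamine hydrochloride, CNOC.Cl
Why: Weinreb transamidation by the aluminium amide, directed by the aluminium alkoxide of the free β-hydroxyl, should cleave the exocyclic imide carbonyl and release the auxiliary, the tert-butyl ester and the morpholine amide being too hindered or too unreactive to exchange.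

Step 9
Reactants: 16 C6 Weinreb amide (7R,8S,10R)
Product: 17 8-O-tert-butyldimethylsilyl ether of 16 (7R,8S,10R)
Conditions: t-BuMe2SiOTf, 2,6-lutidine, CH2Cl2, −78 → −20 °C
Reagents that add atoms: tert-butyldimethylsilyl triflate, CC(C)(C)[Si](C)(C)OS(=O)(=O)C(F)(F)F
Why: Silylation of the secondary alcohol with a silyl triflate and a hindered pyridine base at low temperature should cap O8 before any hydroxyl at C6 exists, so that the later lactone can form only at O6.

Step 10
Reactants: 17 8-O-tert-butyldimethylsilyl ether (7R,8S,10R)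
Product: 18 bis(vinyl ketone) (7R,8S,10R): CH2=CH–C6(=O) and CH2=CH–C1(=O), CH2CO2t-Bu on C7, 8-OTBS, 10-O-(E)-1,2-dichlorovinyl
Conditions: CH2=CHMgBr (5 equiv), THF, −78 → 0 °C; inverse quench into cold aq. HCl/NH4Cl
Reagents that add atoms: vinylmagnesium bromide, C=C[Mg]Br
Why: Ketone synthesis by Grignard addition to a Weinreb amide and to a morpholine amide should stop at the stable tetrahedral magnesium chelates, which release the two vinyl ketones (C5 and C2 installed) only on acidic quench, where the liberated amines are protonated and cannot add to the enones.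

Step 11
Reactants: 18 bis(vinyl ketone) (7R,8S,10R)
Product: 19 (6R)-allylic alcohol (6R,7S,8S,10R): C6 carbinol bearing vinyl, C1 vinyl ketone retained
Conditions: 2-methyl-CBS-oxazaborolidine (0.5 equiv; the enantiomer that gives 6R), BH3·SMe2 (1.0 equiv), THF, −40 °C; MeOH
Reagents that add atoms: none
Why: In the Corey–Bakshi–Shibata reduction the catalyst should bind the ketone with the branched C7 residue as the large group and the vinyl group as the small one and deliver hydride to the face that gives 6R (against the weak Felkin preference), the C6 ketone reacting before the C1 ketone on the fully substituted C10; any C1 alcohol formed converges later at 22.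

Step 12
Reactants: 19 (6R)-allylic alcohol (6R,7S,8S,10R)
Product: 20 trans-lactone diene (6R,7S,8S,10R): γ-vinyl butyrolactone O6–C12(=O)–C11–C7, with the C8(OTBS)–C9H2–C10(Me)(O-dichlorovinyl)–C1(=O)–CH=CH2 chain on C7
Conditions: CF3CO2H, CH2Cl2, 0 °C
Reagents that add atoms: none
Why: Acid-mediated cleavage of the tert-butyl ester with lactonisation onto the only free hydroxyl should give the γ-lactone with retention at C6, trans-disubstituted because O6 and the C11 branch are syn along the chain.

Step 13
Reactants: 20 trans-lactone diene (6R,7S,8S,10R)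
Product: 21 cis-cyclooctenone (6R,7S,8S,10R): ring C1(=O)–C2H=C5H–C6–C7–C8–C9–C10, trans-fused 6,12-lactone, 8-OTBS, 10-methyl, 10-O-(E)-1,2-dichlorovinyl
Conditions: second-generation Grubbs catalyst (H2IMes)(PCy3)Cl2Ru=CHPh (10 mol %), 1,4-benzoquinone (20 mol %), CH2Cl2 (1 mM), 40 °C
Reagents that add atoms: none
Why: In ring-closing olefin metathesis the carbene formed at the C6 vinyl group should close onto the enone olefin, helped by the trans-fused lactone and the quaternary C10, the eight-membered ring allowing only the cis olefin and the chlorinated enol ether being inert to the carbene.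

Step 14
Reactants: 21 cis-cyclooctenone (6R,7S,8S,10R)
Product: 22 allylic alcohol–lactol (6R,7S,8S,10R; mixture at C1 and C12): C1 carbinol, C12 hemiacetal, otherwise as 21
Conditions: i-Bu2AlH, CH2Cl2, −78 °C; aq. potassium sodium tartrate
Reagents that add atoms: none
Why: Hydride reduction with i-Bu2AlH at −78 °C should take the enone to the allylic alcohol (1,2-reduction) and the lactone to the lactol, so that no carbonyl group meets the organolithium step; the two new centres return to carbonyl carbons later.

Step 15
Reactants: 22 allylic alcohol–lactol (6R,7S,8S,10R)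
Product: 24 ynol ether triol (6R,7S,8S,10R): 10-O–C3≡C4–C15H2OH, free 1-OH and lactol OH, 8-OTBS, via trilithium alkoxyacetylide 23 (not isolated)
Conditions: n-BuLi (4.5 equiv), THF, −78 → −40 °C (22 added to the base); CH2O (gas), −78 → −20 °C; aq. NaHCO3
Reagents that add atoms: formaldehyde, C=O
Why: In the second stage of the trichloroethylene route, n-BuLi should remove the vinylic hydrogen, chloride is eliminated and lithium–chlorine exchange gives the lithium alkoxyacetylide, which adds to formaldehyde (C15), the two hydroxyls being protected as lithium alkoxides and the lactolate staying closed at −78 °C.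

Step 16
Reactants: 24 ynol ether triol (6R,7S,8S,10R)
Product: 25 15-O-tert-butyldimethylsilyl ether of 24 (6R,7S,8S,10R)
Conditions: t-BuMe2SiCl (1.05 equiv), imidazole, CH2Cl2, −20 → 0 °C
Reagents that add atoms: tert-butyldimethylsilyl chloride, CC(C)(C)[Si](C)(C)Cl
Why: Selective silylation with a bulky silyl chloride should take the primary propargylic alcohol well before the hindered C1 carbinol or the lactol hydroxyl, as in the 6-O-silylation of free hexoses.

Step 17
Reactants: 25 15-O-tert-butyldimethylsilyl ether (6R,7S,8S,10R)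
Product: 26 photosubstrate (6R,7S,8S,10R): cis-cyclooctenone with trans-fused 6,12-lactone, 8-OTBS and the C10 alkynyl ether O–C≡C–CH2OTBS
Conditions: (n-Pr)4N[RuO4] (10 mol %), N-methylmorpholine N-oxide, 4 Å molecular sieves, CH2Cl2, 0 → 20 °C
Reagents that add atoms: none
Why: The Ley–Griffith oxidation should convert the allylic alcohol into the enone and the lactol into the lactone in one neutral operation, with no acid that would hydrate the ynol ether.

Step 18
Reactants: 26 photosubstrate (6R,7S,8S,10R)
Product: 27 cis-fused tricyclic cyclobutene (2R,5S,6R,7S,8S,10R): cyclobutene C2–C3=C4–C5 with C15H2OTBS on C4, five-membered ring O–C3–C2–C1(=O)–C10, eight-membered ring and lactone as in 26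
Conditions: hν (365 nm), degassed MeCN (1 mM), solid K2CO3, −30 °C
Reagents that add atoms: none
Why: Proposed new method: n→π* excitation and intersystem crossing should give the twisted triplet enone, whose α-carbon C2 bonds first to the ynol ether carbon C3, and the resulting 1,4-diradical (alkyl at C5, vinyl at C4) closes C4–C5 after spin inversion; the closest known reaction type is the intramolecular enone–alkyne [2+2] photocycloaddition through a three-atom tether, which gives the same kind of strained ring-fusion cyclobutene but has not been shown with an ynol ether or on an eight-membered enone. The five-membered ring O–C3–C2–C1–C10 closes in the 5-exo-dig (1,5) mode, and the cyclobutene closes by recombination of the diradical. C2 is set by C10, because the O–C10–C1 tether reaches C2 only on the enone face syn to the C10 oxygen (C1 becomes a one-atom bridge between C2 and C10). C5 is set by collapse of the short-lived diradical on that same face, which gives the cis fusion of the four- and eight-membered rings. The step needs the straight and not the crossed adduct and freedom from secondary photochemistry: the three-atom tether secures the first (C2–C4 bonding would require a six-membered first closure), and irradiation at 365 nm and −30 °C, where the β,γ-unsaturated ketone product absorbs little and does not yet open, should secure the second.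

Step 19
Reactants: 27 cis-fused tricyclic cyclobutene
Product: 28 furanone dienone (6R,7S,8S,10R): ten-membered ring with C2=C3 in the 3(2H)-furanone and ring-cis C4=C5, 15-OTBS, 8-OTBS, saturated 6,12-lactone
Conditions: toluene, 60 °C, dark (27 used without purification)
Reagents that add atoms: none
Why: Thermal conrotatory 4π electrocyclic opening of the strained cyclobutene (two-carbon ring expansion) should break C2–C5, and because the furanone ring forces C1 outward at C2, C6 turns inward at C5 and the ring-trans C2=C3, ring-cis C4=C5 dienone results.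

Step 20
Reactants: 28 furanone dienone (6R,7S,8S,10R)
Product: 32 α-methylene lactone (6R,7S,8S,10R): C11=C13H2, otherwise as 28, via lithium enolate 29 (not isolated), via Mannich base 30 (not isolated), via methiodide 31 (not isolated)
Conditions: LiN(i-Pr)2, THF, −78 °C; CH2=NMe2+ I−, −78 → 0 °C; MeI, THF/MeOH, 20 °C; aq. NaHCO3, CH2Cl2
Reagents that add atoms: Eschenmoser's salt (N,N-dimethylmethyleneiminium iodide), C=[N+](C)C.[I-]
Why: In the Eschenmoser methylenation, kinetic deprotonation should occur at the only enolisable α-CH2 (C11; the furanone ketone has no α-hydrogen), the enolate is aminomethylated, and quaternisation followed by mild base-induced elimination gives the exocyclic alkene.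

Step 21
Reactants: 32 α-methylene lactone (6R,7S,8S,10R)
Product: 33 8,15-diol (6R,7R,8S,10R)
Conditions: HF·pyridine, pyridine, THF, 0 → 20 °C
Reagents that add atoms: none
Why: Fluoride-mediated desilylation under buffered, weakly acidic conditions should remove both silyl ethers without the base that could cause translactonisation to O8 or conjugate addition to the methylene lactone.

Step 22
Reactants: 33 8,15-diol (6R,7R,8S,10R)
Product: 34 15-acetate with free 8-OH (6R,7R,8S,10R)
Conditions: Ac2O (1.1 equiv), 2,4,6-collidine, CH2Cl2, −40 → 0 °C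
Reagents that add atoms: acetic anhydride, CC(=O)OC(C)=O
Why: Selective acylation with limiting anhydride and a hindered pyridine base at low temperature should esterify the primary allylic alcohol before the hindered secondary ring alcohol.

Step 23
Reactants: 34 15-acetate (6R,7R,8S,10R)
Product: 35 target CNP0179932.1 (6R,7R,8S,10R)
Conditions: methacrylic anhydride, Et3N, DMAP (cat.), CH2Cl2, 0 → 20 °C
Reagents that add atoms: methacrylic anhydride, C=C(C)C(=O)OC(=O)C(C)=C
Why: DMAP-catalysed esterification of the remaining secondary alcohol with methacrylic anhydride should complete the target without touching any stereocentre.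

Compound list
1 | (S)-lactic acid | C[C@H](O)C(=O)O | starting material
2 | (2S,5S)-2-tert-butyl-5-methyl-1,3-dioxolan-4-one | C[C@@H]1O[C@H](C(C)(C)C)OC1=O | intermediate
3 | lithium enolate of 2 | CC1=C([O-])O[C@@H](C(C)(C)C)O1.[Li+] | intermediate
4 | (2S,5R)-2-tert-butyl-5-methyl-5-(prop-2-enyl)-1,3-dioxolan-4-one | C[C@]1(CC=C)O[C@H](C(C)(C)C)OC1=O | intermediate
5 | (R)-2-hydroxy-2-methyl-1-(morpholin-4-yl)pent-4-en-1-one | C=CC[C@@](C)(O)C(=O)N1CCOCC1 | intermediate
6 | potassium alkoxide of 5 | C=CC[C@@](C)([O-])C(=O)N1CCOCC1.[K+] | intermediate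
7 | (R)-2-[(E)-1,2-dichloroethenyloxy]-2-methyl-1-(morpholin-4-yl)pent-4-en-1-one | C=CC[C@@](C)(O/C(Cl)=C\Cl)C(=O)N1CCOCC1 | intermediate
8 | secondary ozonide (1,2,4-trioxolane) of 7 | C1OC(OO1)C[C@@](C)(O/C(Cl)=C\Cl)C(=O)N1CCOCC1 | intermediate
9 | (R)-3-[(E)-1,2-dichloroethenyloxy]-3-methyl-4-(morpholin-4-yl)-4-oxobutanal | O=CC[C@@](C)(O/C(Cl)=C\Cl)C(=O)N1CCOCC1 | intermediate
10 | (R)-4-benzyl-1,3-oxazolidin-2-one | O=C1N[C@H](Cc2ccccc2)CO1 | starting material
11 | 4-tert-butoxy-4-oxobutanoic acid | CC(C)(C)OC(=O)CCC(=O)O | starting material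
12 | mixed anhydride of 11 with pivalic acid | CC(C)(C)OC(=O)CCC(=O)OC(=O)C(C)(C)C | intermediate
13 | tert-butyl 4-[(4R)-4-benzyl-2-oxo-1,3-oxazolidin-3-yl]-4-oxobutanoate | CC(C)(C)OC(=O)CCC(=O)N1[C@H](Cc2ccccc2)COC1=O | intermediate
14 | (Z)-di-n-butylboron enolate of 13 | CCCCB(CCCC)O/C(=C\CC(=O)OC(C)(C)C)N1[C@H](Cc2ccccc2)COC1=O | intermediate
15 | syn-aldol adduct (7R,8S,10R) | CC(C)(C)OC(=O)C[C@H]([C@@H](O)C[C@@](C)(O/C(Cl)=C\Cl)C(=O)N1CCOCC1)C(=O)N1[C@H](Cc2ccccc2)COC1=O | intermediate
16 | C6 Weinreb amide (7R,8S,10R) | CC(C)(C)OC(=O)C[C@H]([C@@H](O)C[C@@](C)(O/C(Cl)=C\Cl)C(=O)N1CCOCC1)C(=O)N(C)OC | intermediate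
17 | 8-O-TBS Weinreb amide (7R,8S,10R) | CC(C)(C)OC(=O)C[C@H]([C@@H](O[Si](C)(C)C(C)(C)C)C[C@@](C)(O/C(Cl)=C\Cl)C(=O)N1CCOCC1)C(=O)N(C)OC | intermediate
18 | bis(vinyl ketone) (7R,8S,10R) | CC(C)(C)OC(=O)C[C@H]([C@@H](O[Si](C)(C)C(C)(C)C)C[C@@](C)(O/C(Cl)=C\Cl)C(=O)C=C)C(=O)C=C | intermediate
19 | (6R)-allylic alcohol (6R,7S,8S,10R) | CC(C)(C)OC(=O)C[C@H]([C@@H](O[Si](C)(C)C(C)(C)C)C[C@@](C)(O/C(Cl)=C\Cl)C(=O)C=C)[C@H](O)C=C | intermediate
20 | trans-lactone diene (6R,7S,8S,10R) | C=CC(=O)[C@](C)(O/C(Cl)=C\Cl)C[C@H](O[Si](C)(C)C(C)(C)C)[C@H]1CC(=O)O[C@@H]1C=C | intermediate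
21 | cis-cyclooctenone lactone with dichlorovinyl ether (6R,7S,8S,10R) | CC(C)(C)[Si](C)(C)O[C@H]1C[C@@](C)(O/C(Cl)=C\Cl)C(=O)/C=C\[C@H]2OC(=O)C[C@H]12 | intermediate
22 | allylic alcohol–lactol (6R,7S,8S,10R; C1, C12 mixtures) | CC(C)(C)[Si](C)(C)O[C@H]1C[C@@](C)(O/C(Cl)=C\Cl)C(O)/C=C\[C@H]2OC(O)C[C@H]12 | intermediate
23 | trilithium alkoxyacetylide | CC(C)(C)[Si](C)(C)O[C@H]1C[C@@](C)(OC#C[Li])C(O[Li])/C=C\[C@H]2OC(O[Li])C[C@H]12 | intermediate
24 | ynol ether triol (6R,7S,8S,10R; C1, C12 mixtures) | CC(C)(C)[Si](C)(C)O[C@H]1C[C@@](C)(OC#CCO)C(O)/C=C\[C@H]2OC(O)C[C@H]12 | intermediate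
25 | 15-O-TBS ynol ether diol (6R,7S,8S,10R; C1, C12 mixtures) | CC(C)(C)[Si](C)(C)O[C@H]1C[C@@](C)(OC#CCO[Si](C)(C)C(C)(C)C)C(O)/C=C\[C@H]2OC(O)C[C@H]12 | intermediate
26 | photosubstrate: cis-cyclooctenone, fused lactone, C10 alkynyl ether (6R,7S,8S,10R) | CC(C)(C)[Si](C)(C)O[C@H]1C[C@@](C)(OC#CCO[Si](C)(C)C(C)(C)C)C(=O)/C=C\[C@H]2OC(=O)C[C@H]12 | intermediate
27 | cis-fused tricyclic cyclobutene (2R,5S,6R,7S,8S,10R) | CC(C)(C)[Si](C)(C)O[C@H]1C[C@@]2(C)OC3=C(CO[Si](C)(C)C(C)(C)C)[C@H]([C@H]3C2=O)[C@H]2OC(=O)C[C@H]12 | intermediate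
28 | furanone dienone, bis-TBS ether (6R,7S,8S,10R) | CC(C)(C)[Si](C)(C)O[C@H]1C[C@@]2(C)OC(=CC2=O)/C(CO[Si](C)(C)C(C)(C)C)=C\[C@H]2OC(=O)C[C@H]12 | intermediate
29 | lithium lactone enolate of 28 | CC(C)(C)[Si](C)(C)O[C@H]1C[C@@]2(C)OC(=CC2=O)/C(CO[Si](C)(C)C(C)(C)C)=C\[C@H]2OC([O-])=C[C@H]12.[Li+] | intermediate
30 | Mannich base (11-dimethylaminomethyl lactone) | CC(C)(C)[Si](C)(C)O[C@H]1C[C@@]2(C)OC(=CC2=O)/C(CO[Si](C)(C)C(C)(C)C)=C\[C@H]2OC(=O)C(CN(C)C)[C@H]12 | intermediate
31 | methiodide of 30 | CC(C)(C)[Si](C)(C)O[C@H]1C[C@@]2(C)OC(=CC2=O)/C(CO[Si](C)(C)C(C)(C)C)=C\[C@H]2OC(=O)C(C[N+](C)(C)C)[C@H]12.[I-] | intermediate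
32 | α-methylene lactone, bis-TBS ether (6R,7S,8S,10R) | CC(C)(C)[Si](C)(C)O[C@H]1C[C@@]2(C)OC(=CC2=O)/C(CO[Si](C)(C)C(C)(C)C)=C\[C@H]2OC(=O)C(=C)[C@H]12 | intermediate
33 | 8,15-diol (6R,7R,8S,10R) | O[C@H]1C[C@@]2(C)OC(=CC2=O)/C(CO)=C\[C@H]2OC(=O)C(=C)[C@H]12 | intermediate
34 | 15-acetate, 8-OH (6R,7R,8S,10R) | O[C@H]1C[C@@]2(C)OC(=CC2=O)/C(COC(C)=O)=C\[C@H]2OC(=O)C(=C)[C@H]12 | intermediate
35 | CNP0179932.1 (6R,7R,8S,10R) | C=C(C)C(=O)O[C@H]1C[C@@]2(C)OC(=CC2=O)/C(COC(C)=O)=C\[C@H]2OC(=O)C(=C)[C@H]12 | target

Total step count: 23. Longest linear sequence: 22 steps (steps 1–5 and 7–23, from (S)-lactic acid); step 6 is the one-step side branch.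

Steps most likely to fail

Step 18 (photocycloaddition). The excited cis-cyclooctenone may relax by twisting to the strained trans-enone faster than C2 bonds to C3, after which ground-state dimerisation or a trans-fused addition would take over. Continued irradiation may also send the β,γ-unsaturated ketone product into a 1,3-acyl shift, and the tertiary ynol ether may be lost by retro-ene fragmentation if the solution warms. The fallback replaces the excited state by ground-state catalysis and sets out from 26. AgNTf2 (10 mol %) in CH2Cl2 at −40 → 0 °C should promote a stepwise [2+2] of the Ficini type, established for siloxy alkynes and ynamides with cyclic enones. The nucleophilic C4 of the ynol ether adds to C5 of the silver-activated enone and the C2 enolate closes onto C3. The cis ring fusion follows from the cis enone, and the route is rejoined at 27 without any new compound.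

Step 15 (unmasking the ynol ether). Butyllithium may add to the open hydroxy-aldehyde form of the lithium lactolate, or the neighbouring C1 alkoxide may add to the transient chloroalkynyl ether before lithium–chlorine exchange. The fallback removes both free alkoxides and sets out from 22. Me3SiCl and imidazole in CH2Cl2 should give the bis(trimethylsilyl) ether F1. The same n-BuLi and CH2O sequence then gives the propargylic alcohol F2, and t-BuMe2SiCl with imidazole gives the mixed silyl ether F3. K2CO3 in MeOH should then remove only the two trimethylsilyl groups, and the route is rejoined at 25.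

Step 13 (eight-membered ring closure). Intermolecular metathesis may outrun the slow closure onto the electron-poor, neopentyl enone olefin and lead to oligomers, and the catalyst may decompose before turnover. The fallback closes the ring at the alcohol oxidation level, where both olefins are electron-neutral, and sets out from 20. Luche reduction (NaBH4, CeCl3·7H2O, MeOH, −78 °C) should give the C1 allylic alcohol F4 as a mixture of epimers. Ring-closing metathesis with the same catalyst should give the cyclooctenol lactone F5. Reduction of the lactone alone with i-Bu2AlH then rejoins the route at 22.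

Further compounds
F0 | step 18 | none | none
F1 | step 15 | bis(trimethylsilyl) ether of 22 (1-OTMS, lactol OTMS) | CC(C)(C)[Si](C)(C)O[C@H]1C[C@@](C)(O/C(Cl)=C\Cl)C(O[Si](C)(C)C)/C=C\[C@H]2OC(O[Si](C)(C)C)C[C@H]12
F2 | step 15 | bis(trimethylsilyl) ynol ether with free 15-OH | CC(C)(C)[Si](C)(C)O[C@H]1C[C@@](C)(OC#CCO)C(O[Si](C)(C)C)/C=C\[C@H]2OC(O[Si](C)(C)C)C[C@H]12
F3 | step 15 | 15-O-TBS bis(trimethylsilyl) ynol ether | CC(C)(C)[Si](C)(C)O[C@H]1C[C@@](C)(OC#CCO[Si](C)(C)C(C)(C)C)C(O[Si](C)(C)C)/C=C\[C@H]2OC(O[Si](C)(C)C)C[C@H]12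
F4 | step 13 | C1 allylic alcohol of lactone diene 20 (C1 epimers) | C=CC(O)[C@](C)(O/C(Cl)=C\Cl)C[C@H](O[Si](C)(C)C(C)(C)C)[C@H]1CC(=O)O[C@@H]1C=C
F5 | step 13 | cis-cyclooctenol lactone with dichlorovinyl ether (C1 epimers) | CC(C)(C)[Si](C)(C)O[C@H]1C[C@@](C)(O/C(Cl)=C\Cl)C(O)/C=C\[C@H]2OC(=O)C[C@H]12
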